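Ring A (the cyclopentane, C4a–C5–C6–C7–C7a) is cut at C5–C6. With C6 as a ketone, C6, C7, C7a, C4a and C5 are the five carbons of a 4-pentenal whose alkene is an exocyclic methylene (C4a=C5) on the piperidine (ring B). One rhodium-mediated intramolecular hydroacylation therefore closes ring A, forms C5–C6 and sets C4a with a cis ring fusion. The precursor is a cis-3,5-disubstituted 4-methylidenepiperidine: C4 methyl on one side, an (S)-configured propanal arm (C7, C6) at C7a on the other, nitrogen masked as a tert-butyl carbamate whose carbonyl carbon later becomes the N-methyl group. The C6 ester is introduced last with inversion.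

Key step: step 5

Remark: in the Why lines the atoms of every intermediate carry the cyclopenta[c]pyridine numbers of the target core (C1, N2, C3, C4, C4a, C5, C6, C7, C7a); compound names use their own locants.
Assumption: a free tertiary amine would bind rhodium and epimerise the α-branched aldehyde, so nitrogen is carried as its tert-butyl carbamate until step 6; the hydride in step 6 is assumed to attack the exo face of the cis-fused ketone.

Step 1
Reactants: 1 tert-butyl 3-methyl-4-oxopiperidine-1-carboxylate (racemic, in excess); 2 (E)-1-nitroprop-1-ene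
Product: 3 tert-butyl (5R)-3-methyl-5-[(2S)-1-nitropropan-2-yl]-4-oxopiperidine-1-carboxylate (mixture of epimers at the methyl-bearing C3)
Conditions: 1 (3 equiv), (S)-1-[3,5-bis(trifluoromethyl)phenyl]-3-(pyrrolidin-2-ylmethyl)thiourea (20 mol%), n-PrCO2H (10 mol%), toluene, 0 °C
Reagents that add atoms: none
Why: Enamine-catalysed asymmetric Michael addition to a nitroalkene: the pyrrolidine condenses on the less substituted side of 1, the thiourea binds the nitro group, and C–C bond formation through the synclinal open transition state known for this catalyst class with cyclic ketones sets the syn pair C7a/C7 [(5R,2′S) in 3] under catalyst control, while C4 is left as a mixture for step 2 and the slower-reacting enantiomer of 1 stays behind.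

Step 2
Reactants: 3 tert-butyl (5R)-3-methyl-5-[(2S)-1-nitropropan-2-yl]-4-oxopiperidine-1-carboxylate
Product: 5 tert-butyl (3R,5S)-3-[(2S)-1,1-dimethoxypropan-2-yl]-5-methyl-4-oxopiperidine-1-carboxylate, via cis nitronate sodium salt 4 (not isolated)
Conditions: NaOMe (1.5 equiv), MeOH, 0 °C to rt; then added to H2SO4/MeOH, −40 °C; aq. NaHCO3
Reagents that add atoms: methanol (CO)
Why: Nef reaction in its acetal-forming variant preceded by thermodynamic epimerisation: methoxide first stores the nitro group as nitronate 4, whose charge and branched chain disfavour enolisation toward C7a, so the excess base equilibrates only the C4 methyl centre to the diequatorial cis-3,5 ketone before cold methanolic acid solvolyses the nitronate to the dimethyl acetal, C7 being non-enolisable throughout.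

Step 3
Reactants: 5 tert-butyl (3R,5S)-3-[(2S)-1,1-dimethoxypropan-2-yl]-5-methyl-4-oxopiperidine-1-carboxylate
Product: 6 tert-butyl (3S,5R)-3-[(2S)-1,1-dimethoxypropan-2-yl]-5-methyl-4-methylidenepiperidine-1-carboxylate
Conditions: Cp2TiMe2 (2 equiv), toluene, 70 °C, dark
Reagents that add atoms: dimethyltitanocene ([CH-]1C=CC=C1.[CH-]1C=CC=C1.[CH3-].[CH3-].[Ti+4])
Why: Petasis methylenation: Cp2TiMe2 loses methane on heating and the resulting Cp2Ti=CH2 converts the hindered ketone into the exocyclic C4a=C5 alkene through an oxatitanacyclobutane under non-basic conditions, so the flanking C4 and C7a centres cannot epimerise and the acetal and carbamate are left alone.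

Step 4
Reactants: 6 tert-butyl (3S,5R)-3-[(2S)-1,1-dimethoxypropan-2-yl]-5-methyl-4-methylidenepiperidine-1-carboxylate
Product: 7 tert-butyl (3R,5S)-3-methyl-4-methylidene-5-[(2S)-1-oxopropan-2-yl]piperidine-1-carboxylate
Conditions: TsOH·H2O (10 mol%), acetone/H2O (10:1), rt; used directly
Reagents that add atoms: water (O)
Why: Mild acid-catalysed acetal hydrolysis releases the aldehyde without cleaving the tert-butyl carbamate or moving the exocyclic alkene, and because no basic amine is present the C7 centre alpha to the new aldehyde keeps its configuration.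

Step 5
Reactants: 7 tert-butyl (3R,5S)-3-methyl-4-methylidene-5-[(2S)-1-oxopropan-2-yl]piperidine-1-carboxylate
Product: 8 tert-butyl (4R,4aS,7S,7aR)-4,7-dimethyl-6-oxooctahydro-2H-cyclopenta[c]pyridine-2-carboxylate
Conditions: RhCl(PPh3)3 (0.5 equiv), degassed CH2Cl2, rt
Reagents that add atoms: none
Why: Monovalent rhodium inserts into the aldehyde C–H bond to give an acyl rhodium hydride, which coordinates the exocyclic C4a=C5 alkene, transfers hydride to C4a while rhodium bonds to C5, and then forms C5–C6 by reductive elimination from the six-membered acyl-alkyl rhodacycle. The closest known reaction is the RhCl(PPh3)3-mediated cyclisation of 3,4-disubstituted 4-pentenals to cis-3,4-disubstituted cyclopentanones. Ring A closes in a formally 5-endo-trig mode, which is possible here because the bond is made by reductive elimination at the metal and not by direct attack of C6 on the alkene. The only new stereocentre, C4a, is controlled by the face of hydride delivery: the cis C4 methyl and C7a side chain lock the piperidine in the diequatorial chair, allylic 1,3-strain turns the C7–H bond into the alkene plane, and for the (7S) configuration this leaves the acyl rhodium over the face syn to the axial H4 and H7a, so H4a enters cis to both and the ring fusion is cis. The step needs hydroacylation to outrun decarbonylation and alkene migration and needs this facial selectivity; the 1,1-disubstituted alkene, the non-coordinating carbamate nitrogen and the matched C7 configuration secure them. C4, C7 and C7a are carried through unchanged.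

Step 6
Reactants: 8 tert-butyl (4R,4aS,7S,7aR)-4,7-dimethyl-6-oxooctahydro-2H-cyclopenta[c]pyridine-2-carboxylate
Product: 10 (4R,4aS,6S,7S,7aR)-2,4,7-trimethyloctahydro-1H-cyclopenta[c]pyridin-6-ol, via lithium alkoxide 9 (not isolated)
Conditions: LiAlH4 (4 equiv), THF, −78 °C to 0 °C, then reflux; H2O/aq. NaOH work-up
Reagents that add atoms: none
Why: Hydride reduction: at low temperature LiAlH4 attacks the C6 ketone from the exo face of the cis-fused bicycle (the face of H4a and H7a, away from the pseudoaxial C1 methylene), setting C6 as the (6S) alkoxide 9, and on heating the same reagent reduces the carbamate to the N-methyl amine (carbamate-to-methylamine reduction).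

Step 7
Reactants: 11 (S)-citronellol [(3S)-3,7-dimethyloct-6-en-1-ol]
Product: 12 tert-butyl{[(3S)-3,7-dimethyloct-6-en-1-yl]oxy}dimethylsilane
Conditions: TBSCl, imidazole, DMF, rt
Reagents that add atoms: tert-butyldimethylsilyl chloride (CC(C)(C)[Si](C)(C)Cl)
Why: Standard imidazole-assisted silylation of the primary alcohol masks the hydroxyl for the oxidation and esterification steps and leaves the C3 stereocentre untouched.

Step 8
Reactants: 12 tert-butyl{[(3S)-3,7-dimethyloct-6-en-1-yl]oxy}dimethylsilane
Product: 14 (4S)-6-{[tert-butyl(dimethyl)silyl]oxy}-4-methylhexanal, via ozonide 13 (not isolated)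
Conditions: O3, CH2Cl2, −78 °C; then PPh3, −78 °C to rt
Reagents that add atoms: ozone ([O-][O+]=O)
Why: Ozonolysis of the trisubstituted alkene by cycloaddition to ozonide 13 followed by reductive cleavage with PPh3 gives the aldehyde and acetone, with the silyl ether and the remote stereocentre unaffected.

Step 9
Reactants: 14 (4S)-6-{[tert-butyl(dimethyl)silyl]oxy}-4-methylhexanal
Product: 15 ethyl (2E,6S)-8-{[tert-butyl(dimethyl)silyl]oxy}-2,6-dimethyloct-2-enoate
Conditions: Ph3P=C(CH3)CO2Et (1.3 equiv), CH2Cl2, rt
Reagents that add atoms: ethyl 2-(triphenyl-λ5-phosphanylidene)propanoate (CCOC(=O)C(C)=P(c1ccccc1)(c1ccccc1)c1ccccc1)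
Why: Wittig olefination with a stabilised, alpha-methyl-substituted ylide is reversible in its addition step and therefore gives the (E)-trisubstituted enoate.

Step 10
Reactants: 15 ethyl (2E,6S)-8-{[tert-butyl(dimethyl)silyl]oxy}-2,6-dimethyloct-2-enoate
Product: 16 (2E,6S)-8-{[tert-butyl(dimethyl)silyl]oxy}-2,6-dimethyloct-2-enoic acid
Conditions: LiOH, THF/MeOH/H2O, rt; then 1 M HCl to pH 4
Reagents that add atoms: lithium hydroxide ([Li+].[OH-])
Why: Saponification with hydroxide cleaves the ethyl ester, while the primary silyl ether and the trisubstituted alkene are stable to these conditions.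

Step 11
Reactants: 10 (4R,4aS,6S,7S,7aR)-2,4,7-trimethyloctahydro-1H-cyclopenta[c]pyridin-6-ol; 16 (2E,6S)-8-{[tert-butyl(dimethyl)silyl]oxy}-2,6-dimethyloct-2-enoic acid
Product: 17 (4R,4aS,6R,7S,7aR)-2,4,7-trimethyloctahydro-1H-cyclopenta[c]pyridin-6-yl (2E,6S)-8-{[tert-butyl(dimethyl)silyl]oxy}-2,6-dimethyloct-2-enoate
Conditions: PPh3, DIAD, THF, 0 °C to rt
Reagents that add atoms: none
Why: Mitsunobu esterification: the (6S) carbinol is activated as its alkoxyphosphonium ion and displaced by the carboxylate of 16 with inversion (SN2), which sets C6 as (6R) as in the target, a coupling for which secondary cyclopentanols bearing a basic tertiary amine are competent substrates.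

Step 12
Reactants: 17 (4R,4aS,6R,7S,7aR)-2,4,7-trimethyloctahydro-1H-cyclopenta[c]pyridin-6-yl (2E,6S)-8-{[tert-butyl(dimethyl)silyl]oxy}-2,6-dimethyloct-2-enoate
Product: 18 (4R,4aS,6R,7S,7aR)-2,4,7-trimethyloctahydro-1H-cyclopenta[c]pyridin-6-yl (2E,6S)-8-hydroxy-2,6-dimethyloct-2-enoate
Conditions: HF·pyridine, THF, 0 °C to rt; aq. NaHCO3
Reagents that add atoms: none
Why: Fluoride-mediated cleavage of the primary silyl ether, driven by the strong Si–F bond, frees the terminal hydroxyl without affecting the enoate ester or the amine and gives the target.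

Compound list

1 | tert-butyl 3-methyl-4-oxopiperidine-1-carboxylate (racemic) | CC1CN(C(=O)OC(C)(C)C)CCC1=O | starting material
2 | (E)-1-nitroprop-1-ene | C/C=C/[N+](=O)[O-] | starting material
3 | tert-butyl (5R)-3-methyl-5-[(2S)-1-nitropropan-2-yl]-4-oxopiperidine-1-carboxylate, C3 epimer mixture | [O-][N+](=O)C[C@@H](C)[C@@H]1CN(C(=O)OC(C)(C)C)CC(C)C1=O | intermediate
4 | sodium nitronate of tert-butyl (3S,5R)-3-methyl-5-[(2S)-1-nitropropan-2-yl]-4-oxopiperidine-1-carboxylate | [Na+].[O-][N+]([O-])=C[C@@H](C)[C@@H]1CN(C(=O)OC(C)(C)C)C[C@H](C)C1=O | intermediate (not isolated)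
5 | tert-butyl (3R,5S)-3-[(2S)-1,1-dimethoxypropan-2-yl]-5-methyl-4-oxopiperidine-1-carboxylate | COC(OC)[C@@H](C)[C@@H]1CN(C(=O)OC(C)(C)C)C[C@H](C)C1=O | intermediate
6 | tert-butyl (3S,5R)-3-[(2S)-1,1-dimethoxypropan-2-yl]-5-methyl-4-methylidenepiperidine-1-carboxylate | COC(OC)[C@@H](C)[C@@H]1CN(C(=O)OC(C)(C)C)C[C@H](C)C1=C | intermediate
7 | tert-butyl (3R,5S)-3-methyl-4-methylidene-5-[(2S)-1-oxopropan-2-yl]piperidine-1-carboxylate | O=C[C@@H](C)[C@@H]1CN(C(=O)OC(C)(C)C)C[C@H](C)C1=C | intermediate (key-step precursor)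
8 | tert-butyl (4R,4aS,7S,7aR)-4,7-dimethyl-6-oxooctahydro-2H-cyclopenta[c]pyridine-2-carboxylate | O=C1C[C@@H]2[C@@H](CN(C(=O)OC(C)(C)C)C[C@@H]2C)[C@@H]1C | intermediate (key-step product)
9 | lithium (4R,4aS,6S,7S,7aR)-2-(tert-butoxycarbonyl)-4,7-dimethyloctahydro-1H-cyclopenta[c]pyridin-6-olate | [Li+].[O-][C@H]1C[C@@H]2[C@@H](CN(C(=O)OC(C)(C)C)C[C@@H]2C)[C@@H]1C | intermediate (not isolated)
10 | (4R,4aS,6S,7S,7aR)-2,4,7-trimethyloctahydro-1H-cyclopenta[c]pyridin-6-ol | O[C@H]1C[C@@H]2[C@@H](CN(C)C[C@@H]2C)[C@@H]1C | intermediate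
11 | (S)-citronellol, (3S)-3,7-dimethyloct-6-en-1-ol | CC(C)=CCC[C@H](C)CCO | starting material
12 | tert-butyl{[(3S)-3,7-dimethyloct-6-en-1-yl]oxy}dimethylsilane | CC(C)=CCC[C@H](C)CCO[Si](C)(C)C(C)(C)C | intermediate
13 | 3-[(3S)-5-{[tert-butyl(dimethyl)silyl]oxy}-3-methylpentyl]-5,5-dimethyl-1,2,4-trioxolane (ozonide) | CC1(C)OOC(CC[C@H](C)CCO[Si](C)(C)C(C)(C)C)O1 | intermediate (not isolated)
14 | (4S)-6-{[tert-butyl(dimethyl)silyl]oxy}-4-methylhexanal | O=CCC[C@H](C)CCO[Si](C)(C)C(C)(C)C | intermediate
15 | ethyl (2E,6S)-8-{[tert-butyl(dimethyl)silyl]oxy}-2,6-dimethyloct-2-enoate | C/C(=C\CC[C@H](C)CCO[Si](C)(C)C(C)(C)C)C(=O)OCC | intermediate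
16 | (2E,6S)-8-{[tert-butyl(dimethyl)silyl]oxy}-2,6-dimethyloct-2-enoic acid | C/C(=C\CC[C@H](C)CCO[Si](C)(C)C(C)(C)C)C(=O)O | intermediate
17 | (4R,4aS,6R,7S,7aR)-2,4,7-trimethyloctahydro-1H-cyclopenta[c]pyridin-6-yl (2E,6S)-8-{[tert-butyl(dimethyl)silyl]oxy}-2,6-dimethyloct-2-enoate | C/C(=C\CC[C@H](C)CCO[Si](C)(C)C(C)(C)C)C(=O)O[C@@H]1C[C@@H]2[C@@H](CN(C)C[C@@H]2C)[C@@H]1C | intermediate
18 | (4R,4aS,6R,7S,7aR)-2,4,7-trimethyloctahydro-1H-cyclopenta[c]pyridin-6-yl (2E,6S)-8-hydroxy-2,6-dimethyloct-2-enoate | C/C(=C\CC[C@H](C)CCO)C(=O)O[C@@H]1C[C@@H]2[C@@H](CN(C)C[C@@H]2C)[C@@H]1C | target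

Total step count: 12. Longest linear sequence: 8 (steps 1 to 6, 11 and 12, from 1).

Steps most likely to fail

Step 5. The acyl rhodium hydride may lose carbon monoxide (decarbonylation) or move the exocyclic alkene into the ring before insertion, or hydride may be delivered to the other alkene face. The fallback sets out from 6 and returns at 8; it makes the C5–C6 bond by polar umpolung alkylation and sets C4a by hydroboration. 9-BBN in THF should add to the exocyclic alkene from the face of the axial H4 and H7a, because the two equatorial neighbours lie below the alkene plane, giving the B-alkyl borane F1. NaOH/H2O2 oxidises it to the all-cis hydroxymethyl piperidine F2, and TsCl/pyridine gives the tosylate F3. Propane-1,3-dithiol with catalytic I2 exchanges the dimethyl acetal for the 1,3-dithiane F4. n-BuLi (THF, −78 to −20 °C) generates the 2-lithio-1,3-dithiane F5, which closes ring A by 5-exo-tet displacement of the tosylate (Corey–Seebach alkylation) to the spiro dithioketal F6. MeI and CaCO3 in aqueous MeCN unmask the ketone and give 8.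

Step 2. The base equilibration may not stop at C4, since slow enolisation toward C7a would erode the catalyst-set C7a/C7 relationship. The strongly acidic methanolysis may also cleave the tert-butyl carbamate or drive the γ-keto acetal toward a furan. The fallback sets out from 3 and returns at 5; it separates the two events and replaces the solvolytic Nef reaction by a reductive one. DBU in MeCN at rt equilibrates C4 in a monitored operation, and the cis nitro ketone F7 is isolated and freed from any C7a epimer. NaOMe (1.0 equiv) converts F7 into nitronate 4, which buffered aqueous TiCl3 (NH4OAc) reduces to the imine and hydrolyses to the keto aldehyde F8 (reductive Nef reaction); F8 is used at once. HC(OMe)3 with pyridinium p-toluenesulfonate in MeOH acetalises only the aldehyde and gives 5.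

Step 11. The activated alcohol may eliminate toward the cyclopentene, or displacement next to the C7 methyl may be slow; the same remedy applies if hydride attack in step 6 turns out to favour the other face. The fallback sets out from 10 and returns at 17; it inverts C6 by oxidation and reagent-controlled reduction and then forms the ester with retention. Swern oxidation ((COCl)2, DMSO, Et3N) gives the amino ketone F9. LiB(sec-Bu)3H at −78 °C, which should approach anti to the adjacent C7 methyl, gives the (6R) carbinol F10. Steglich esterification of F10 with 16 (EDC·HCl, DMAP, CH2Cl2) gives 17.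

Further compounds

F1 | step 5 | tert-butyl (3R,4S,5R)-4-[(9-borabicyclo[3.3.1]nonan-9-yl)methyl]-3-[(2S)-1,1-dimethoxypropan-2-yl]-5-methylpiperidine-1-carboxylate | COC(OC)[C@@H](C)[C@@H]1CN(C(=O)OC(C)(C)C)C[C@H](C)[C@@H]1CB1C2CCCC1CCC2
F2 | step 5 | tert-butyl (3R,4S,5R)-3-[(2S)-1,1-dimethoxypropan-2-yl]-4-(hydroxymethyl)-5-methylpiperidine-1-carboxylate | COC(OC)[C@@H](C)[C@@H]1CN(C(=O)OC(C)(C)C)C[C@H](C)[C@@H]1CO
F3 | step 5 | tert-butyl (3R,4S,5R)-3-[(2S)-1,1-dimethoxypropan-2-yl]-5-methyl-4-{[(4-methylbenzenesulfonyl)oxy]methyl}piperidine-1-carboxylate | COC(OC)[C@@H](C)[C@@H]1CN(C(=O)OC(C)(C)C)C[C@H](C)[C@@H]1COS(=O)(=O)c1ccc(C)cc1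
F4 | step 5 | tert-butyl (3R,4S,5R)-3-[(1S)-1-(1,3-dithian-2-yl)ethyl]-5-methyl-4-{[(4-methylbenzenesulfonyl)oxy]methyl}piperidine-1-carboxylate | C[C@H](C1SCCCS1)[C@@H]2CN(C(=O)OC(C)(C)C)C[C@H](C)[C@@H]2COS(=O)(=O)c3ccc(C)cc3
F5 | step 5 | 2-lithio derivative of F4 (lithium at the dithiane carbon, the future C6) | [Li]C1(SCCCS1)[C@@H](C)[C@@H]2CN(C(=O)OC(C)(C)C)C[C@H](C)[C@@H]2COS(=O)(=O)c3ccc(C)cc3
F6 | step 5 | tert-butyl (4R,4aS,7S,7aR)-4,7-dimethylhexahydrospiro[cyclopenta[c]pyridine-6,2′-[1,3]dithiane]-2-carboxylate (propane-1,3-diyl dithioketal of 8) | S1CCCSC12C[C@@H]3[C@@H](CN(C(=O)OC(C)(C)C)C[C@@H]3C)[C@@H]2C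
F7 | step 2 | tert-butyl (3S,5R)-3-methyl-5-[(2S)-1-nitropropan-2-yl]-4-oxopiperidine-1-carboxylate | [O-][N+](=O)C[C@@H](C)[C@@H]1CN(C(=O)OC(C)(C)C)C[C@H](C)C1=O
F8 | step 2 | tert-butyl (3S,5R)-3-methyl-4-oxo-5-[(2S)-1-oxopropan-2-yl]piperidine-1-carboxylate | O=C[C@@H](C)[C@@H]1CN(C(=O)OC(C)(C)C)C[C@H](C)C1=O
F9 | step 11 | (4R,4aS,7S,7aR)-2,4,7-trimethyloctahydro-6H-cyclopenta[c]pyridin-6-one | O=C1C[C@@H]2[C@@H](CN(C)C[C@@H]2C)[C@@H]1C
F10 | step 11 | (4R,4aS,6R,7S,7aR)-2,4,7-trimethyloctahydro-1H-cyclopenta[c]pyridin-6-ol | O[C@@H]1C[C@@H]2[C@@H](CN(C)C[C@@H]2C)[C@@H]1C
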